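The target in the beta run reads 37% at 0.417 h and 4% at 2.50 h, so once made it is being lost, and the question is how much of it this flask keeps.

common to all: starting material 0.063 M

| run | reagent in the second phase | remark | time | volume of the second phase over the first |
|---|---|---|---|---|
| beta | 0.16 M | run made earlier |  |  |
| flask | 0.0819 M |  | 8.0 h | 0.25 |

- beta (time / h: target / %): 0.417: 37; 0.833: 28; 1.33: 16; 1.50: 16; 2.00: 10; 2.50: 4

(each reading ± 1.5 percentage points)

- in the second phase: reagent in the second phase; everything else is in the first
- charges count per volume of the first phase; a concentration in a rate is the amount of a species over the volume of its own phase; every rate counts per litre of the first phase
- the numbers in the tables scatter with a standard deviation of 1.5 percentage points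
- the earlier runs hold the two phases in the same ratio of volumes as the flask asked about

- winter: doubling the transfer coefficient of the reagent in the second phase, all else as stated
- dawn: doubling the amount of reagent in the second phase, all else as stated

* the target standing at 8.0 h, as a percentage of the starting material charged
* the change that raises the amount of target at 8.0 h, in percent of the starting material charged most ("none" if none brings more than 2 percentage points) (winter / dawn / none)
* amount of target at 8.0 h, in percent of the starting material charged, after dawn

Two people argue over this flask. The counter puts the zero of the scale at one equivalent of reagent per starting material. The flask is charged with 1.30 equivalents against 2.54 in beta, so it stands close to that zero, and she expects the loss to stop once the reagent is counted off.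

The timekeeper reads a clock instead. Between the first and last beta readings the target falls with a pseudo-first-order constant k_b = 1.07 /h, a reading that carries the scatter. Supposing the loss goes in proportion to the reagent charged, he defines k = k_b × (flask charge / beta charge) = 0.547 /h, the target's loss constant scaled to the reagent charged. That is a half-life of 1.27 h. Starting from the first beta reading, which he borrows for this flask, he gets 0.586% at 8.0 h. This is my reckoning too.

The forecast takes the counter's side, with “reagent runs out within a few hours”: 64% for the target, none as the best change, and 0.1% after dawn. Its target figure stands far higher than the clock's.

The flask gives 4.47%, best change none, and 0.551% after dawn.

    reagent in the reaction phase + target → over-reaction product (k = 0.530 /M/min)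
    starting material + reagent in the reaction phase ⇌ target (K = 16.0 /M, k = 2.70 /M/min)
    reagent in the reaction phase ⇌ reagent in the second phase, rate k3*([reagent in the reaction phase] - [reagent in the second phase]/K3) per volume of the first phase (partition coefficient = 0.720, kL = 0.00720 /min)

In the flask, half of the turnover up to 8.0 h of the step into target was done by 0.408 h, and half of that of the step into over-reaction product by 1.42 h. At 8.00 h the flask holds 39.5% starting material, 4.47% target, 56.0% over-reaction product and 0.00715 M reagent in the reaction phase, with target made at 0.469 of the rate it is used up, each step taken net. The clock's figure lies below the result. The forecast's choice of none agrees with the flask: winter moves the target by −0.2 percentage points and dawn by −3.9 points.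

For the neighbour flask, the same charge read at 3.0 h, k gives 9.01%. The computed result there is 11.3%.

All runs were generated by integration with made-up constants; the scatter is artificial.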